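## Structural features

The target is a linear chain of five six-membered carbocycles, rings A to E, joined by four methylene bridges; it has a mirror plane through ring C and no stereocentre. Rings B, C and D are hexasubstituted benzenes of the butyrylphloroglucinol type: three hydroxyls on alternate carbons, a butanoyl group on the carbon between two of them, and methylene arms on the two carbons that flank the third. Rings A and E are 2-butanoyl-3,5-dihydroxy-4,4-dimethylcyclohexa-2,5-dien-1-ones, enolized triketones with a quaternary gem-dimethyl carbon, each bound to its bridge through its one remaining enol carbon. Since nothing is stereogenic, the problem is one of regiochemistry and of sequence: the order A-B-C-D-E has to be built without the statistical oligomers that formaldehyde condensation of the monomers would give. The fragile elements are the electron-rich diarylmethane bridges (cleaved by strong acid through a stabilized benzylic cation, scrambled by base through retro-Michael fragmentation), the enolized triketones (retro-Claisen cleavage) and the polyphenol rings (oxidation). The hardest ring is C, which has no free carbon and must carry two identical arms and one acyl group in a fixed relation to three oxygens. The key step uses exactly this pattern: ring C has identical arylmethyl groups on the two carbons on either side of one oxygen-bearing carbon, so its six carbons can come from the two alkyne carbons of one arylmethyl ynol ether, the same two carbons a second time in the form of a cyclobutenone, and the two carbons of ketene. The CH2 of ketene ends as the single free ring carbon that later takes the butanoyl group.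

## Logic of the disconnections

**25 to 18 and two copies of 22.** The two bonds cut are those between the methylene carbons on rings A and E and the ring carbons of B and D. These are the only bridges whose two ends differ in kind (dienone on one side, arene on the other). In 18 each of rings B and D has exactly one free carbon and ring C has none, so a twofold coupling can go only one way. The pentamer falls to a symmetric trimer and two copies of one small unit. The forward step must form the new bridges without reopening the two that already exist, which is why it runs through the neutral elimination-addition pair 23 and 24.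

**22 to 21, 20, 19 and 2.** Cut in turn are the bond from the enol carbon to the aminomethyl carbon, the two methyl bonds at the quaternary carbon, and the aryl-acyl bond. Each cut uses the innate nucleophilicity of a phloroglucinol carbon, and the branch ends at 19 and 2. The demand is that geminal methylation in the step from 20 to 21 stops after two methyl groups on one carbon.

**18 to 17.** Eight oxygen-alkyl bonds are cut (six methyl, two ethyl). Free phenols cannot pass through the organometallic and pericyclic steps, and putting all dealkylation into one operation before the end rings arrive keeps the triketones away from a Lewis acid. The demand is that the dealkylation spares the two bridges.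

**17 to 16, then 15 and 2.** The bond between ring C and its butanoyl carbonyl is cut, by way of the ester 16. The only hydroxyl of 15 sits next to the only free carbon of ring C, so acyl transfer from oxygen to carbon can have one outcome. The demand is a Lewis acid mild enough not to acylate rings B and D or to cut the bridges.

**15 to 11 and 8 (key).** Two bonds of ring C are cut: the one between the hydroxyl-bearing carbon and its arm-bearing neighbour, and the one between the other arm-bearing carbon and the ethoxy-bearing carbon that lies between the arms. Ring C with both arms and two of its oxygens is reduced to two derivatives of one building block. The demand is complete regiocontrol in the [2+2] event and a temperature at which 11 opens but 8 does not decompose.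

**11 to 8 and 10 (from 9).** The two ring bonds of the cyclobutenone formed by cycloaddition are cut; 11 is then 8 plus two carbons. The demand is that 10 adds to the internal alkyne faster than it dimerizes.

**8 to 4 and 5, through 6 and 7.** The bond between the benzylic CH2 and the alkyne carbon is cut. The forward step must tolerate the enolizable aryl ketone of 4, which rules out the bare lithium reagent 6 and calls for 7 under palladium catalysis.

**4 to 3, then 1 and 2.** The aryl-CH2Cl bond and the aryl-acyl bond are cut. Both forward substitutions occur on rings whose free positions are equivalent, so no regiochemical question arises.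

## Other disconnections considered

**Alternative 1:** The cut lies in rings A and E, in each between the butanoyl-bearing carbon and the ring carbonyl carbon next to the gem-dimethyl carbon. The precursor A2 is the nonamethyl ether of the B-C-D trimer carrying, on ring B and on ring D, an open chain with three ketone carbonyls and a terminal methyl ester. That is four carbonyl carbons per arm, so "triketo ester" is the more exact term.
- Forward key step: base would deprotonate the methylene between the two chain ketones of each arm, and the enolate would attack the ester (Claisen type, 6-exo-trig), closing both rings to A1.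
- In its favour: two rings close in one operation, the quaternary carbon is already present, and no bridge is formed in the presence of free phenols, so bridge exchange is not an issue at that stage.
- Against it: each arm of A2 must be attached by C-alkylation at one specific carbon of a polycarbonyl chain. The chain can also close through oxygen to a lactone, and alkoxide can cleave it next to the quaternary carbon by retro-Claisen reaction. A1 still carries nine methyl ethers that would have to be removed in the presence of two triketone rings.
- Comparison: on rings formed per step (two against one) and on avoiding a late bridge-forming coupling the alternative is the better. The chosen plan is the better on the end game, since it removes all ethers at 17 before the sensitive rings exist, and on step economy, since 21 needs two steps from 19 whereas the chain of A2 must be built twice on a large intermediate. Mechanistically both rest on classical enolate chemistry at the end rings; the difference is that the chosen plan leaves ring C to a pericyclic construction, which A2 does not address at all.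

**Alternative 2:** The cut removes from ring C the butanoyl group and the hydroxyl oxygen on the adjacent carbon. The precursor A4 is a trimer whose ring C carries a trimethylsilyl group and a triflate on neighbouring carbons.
- Forward key step: fluoride would generate aryne A5; butanoic acid A6 would add through oxygen at the aryne carbon remote from the flanking methoxy group, and the aryl anion next to that methoxy group would take the acyl group from oxygen, giving the ortho-hydroxy ketone A3. No ring closes.
- In its favour: a C-O and a C-C bond are made on adjacent carbons in one step, the regiochemistry follows from the inductive effect of the methoxy group, and no Lewis acid comes near the bridges. On this last point it is better than steps 6 and 7 of the chosen plan.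
- Against it: ring C of A4 is already hexasubstituted, so both arms must be attached by classical benzylation, followed by ortho-silylation and triflation. The aryne is flanked on both sides, the aryl anion may simply be protonated so that only O-arylation results, and the enolizable ketones of rings B and D can add to the aryne.
- Comparison: the alternative builds none of the skeleton of ring C, whereas the chosen key step builds the ring with both arms in place. In regiochemical reliability the two are equal, one controlled by aryne distortion and the other by polarization of ketene and ynol ether. The aryne step replaces two steps by one, but the precursor costs at least three more, so there is no net gain. The end game (ether cleavage, coupling) is the same.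

**Alternative 3:** The cut is made twice in each of rings B and D: between the free CH and the ethoxy-bearing carbon, and between the butanoyl-bearing carbon and the hydroxyl-bearing carbon next to the arm. The precursor A8 is ring C, with its butanoyl group and three methoxy groups, carrying two 1,1,3-tris(trimethylsilyloxy)buta-1,3-dien-2-ylmethyl arms. The partner is ynone A9.
- Forward key step: each diene would add to A9, terminal CH2 to the ethoxy-bearing carbon and ketene acetal carbon to the acyl-bearing carbon, and the adduct would aromatize by loss of one silyloxy group to give A7.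
- In its favour: two rings arise at once, each with its butanoyl group, three differentiated oxygens and the free carbon exactly where the bridge to ring A or E must go. Rings B and D would later need only one ethyl ether each cleaved in place of three methyl ethers, which is better than the chosen plan.
- Against it: tris(silyloxy)dienes of this kind are very moisture-sensitive, two of them would have to be generated with strong base on a ring that itself carries an enolizable ketone, and the donor-substituted ynone is a sluggish acceptor. Ring C with both arms must still be made by classical substitution.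
- Comparison: in bonds and rings formed (four bonds, two rings against two bonds, one ring) the alternative is the better. The chosen plan is the better in that it solves the most congested ring, C, which the alternative leaves untouched. Both rely on matching an oxygenated π-nucleophile with a carbonyl-polarized acceptor and are equal in expected regiocontrol. The step count is comparable: the alternative saves the Fries step but needs a longer preparation of A8.

Key step: step 5

Remark: rings A and E are handled as the enol tautomer drawn for the target; any other tautomer of these enolized triketones is the same compound. The regiochemistry of the key step was re-derived atom by atom and agrees with the structures of 8, 11 and 15.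

## Route

**Step 1**
Reactants: 1 1,3,5-trimethoxybenzene; 2 butanoyl chloride
Product: 3 1-(2,4,6-trimethoxyphenyl)butan-1-one
Conditions: AlCl3 (1.1 equiv), CH2Cl2, 0 °C; ice/1 M HCl
Reagents that add atoms: none
Why: Friedel-Crafts acylation; the three ring CH of 1 are equivalent and strongly activated, the product ketone is deactivated towards a second acylation, and 0 °C keeps AlCl3 from cleaving the methoxy groups next to the new carbonyl.

**Step 2**
Reactants: 3 1-(2,4,6-trimethoxyphenyl)butan-1-one
Product: 4 1-[3-(chloromethyl)-2,4,6-trimethoxyphenyl]butan-1-one
Conditions: (CH2O)n (1.1 equiv), HCl (g), AcOH, 15-20 °C; used at once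
Reagents that add atoms: formaldehyde (as paraformaldehyde), C=O; hydrogen chloride, Cl
Why: Blanc chloromethylation; the two free ring carbons of 3 are equivalent and each lies between two methoxy groups, the ketone damps the ring enough to hold the reaction at one chloromethyl group when formaldehyde is limiting, and the very ionizable benzylic chloride is carried on without storage.

**Step 3**
Reactants: 4 1-[3-(chloromethyl)-2,4,6-trimethoxyphenyl]butan-1-one; 5 ethoxyacetylene
Product: 8 1-[3-(3-ethoxyprop-2-yn-1-yl)-2,4,6-trimethoxyphenyl]butan-1-one, via ethoxyethynyllithium EtOC≡CLi 6 (not isolated), via ethoxyethynylzinc chloride EtOC≡CZnCl 7 (not isolated)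
Conditions: 5, n-BuLi, THF, −78 °C; ZnCl2, −78 → 0 °C; 4, PdCl2(DPEphos) (5 mol %), THF, 0 → 23 °C; pH 8 work-up, Et3N-washed SiO2
Reagents that add atoms: none
Why: Negishi coupling of a benzylic chloride with an alkynylzinc; the zinc acetylide neither adds to nor enolizes the hindered aryl ketone as the lithium acetylide would, the divalent palladium precatalyst is reduced in the flask to zerovalent palladium that inserts readily into the electron-rich benzylic C-Cl bond, and the wide bite angle of DPEphos speeds reductive elimination.

**Step 4**
Reactants: 8 1-[3-(3-ethoxyprop-2-yn-1-yl)-2,4,6-trimethoxyphenyl]butan-1-one; 9 acetyl chloride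
Product: 11 3-ethoxy-2-[(3-butanoyl-2,4,6-trimethoxyphenyl)methyl]cyclobut-2-en-1-one, via ketene 10 (not isolated)
Conditions: 9 (3 equiv, slow addition), Et3N (3.3 equiv), MeCN, 0 → 23 °C
Reagents that add atoms: none
Why: [2+2] cycloaddition of ketene, formed by dehydrochlorination of 9, with an electron-rich ynol ether; the ketene carbonyl carbon bonds to the nucleophilic arylmethyl-bearing alkyne carbon and the CH2 to the ethoxy-bearing carbon, which should give the 3-ethoxy-2-substituted cyclobutenone as the only regioisomer.

**Step 5**
Reactants: 11 3-ethoxy-2-[(3-butanoyl-2,4,6-trimethoxyphenyl)methyl]cyclobut-2-en-1-one; 8 1-[3-(3-ethoxyprop-2-yn-1-yl)-2,4,6-trimethoxyphenyl]butan-1-one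
Product: 15 2,4-bis[(3-butanoyl-2,4,6-trimethoxyphenyl)methyl]-3,5-diethoxyphenol, via vinylketene 12 (not isolated), via vinylcyclobutenone 13 (not isolated), via dienylketene 14 (not isolated)
Conditions: 11 (1.0 equiv), 8 (1.3 equiv), PhMe (0.5 M), 85-90 °C, sealed tube, Ar, dark
Reagents that add atoms: none
Why: Danheiser benzannulation, the closest known reaction being that of cyclobutenones with 1-alkoxyalkynes. Thermal four-electron electrocyclic opening of 11 breaks the bond between its carbonyl carbon and its CH2 and gives vinylketene 12. Regioselective [2+2] cycloaddition of the ketene C=C of 12 with 8 forms the two new skeletal bonds (carbonyl carbon to the arylmethyl-bearing alkyne carbon, arylmethyl-bearing ketene carbon to the ethoxy-bearing alkyne carbon) in racemic 13, whose single quaternary stereocentre is lost again in the next event. A second four-electron opening gives dienylketene 14, and ring C closes by a thermal six-electron disrotatory electrocyclization between the ketene carbon and the terminal CH2, followed by tautomerization of the cyclohexadienone to the phenol. No stereocentre remains, so only regio- and chemoselectivity are needed. The regiochemistry is secured by the polarization of both partners: the ynol ether is nucleophilic at the carbon remote from oxygen and the ketene is electrophilic at its carbonyl carbon, so the two arms end on either side of one ethoxy carbon and the CH from ketene ends next to the hydroxyl. Only the isomer of 14 with ketene and ethoxyvinyl group cis can close, and the other returns to 13 because the opening is reversible. The temperature is held below 100 °C so that 8 does not lose ethene by retro-ene fragmentation, and light is excluded because the aryl butyl ketones would undergo photochemical γ-hydrogen abstraction.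

**Step 6**
Reactants: 15 2,4-bis[(3-butanoyl-2,4,6-trimethoxyphenyl)methyl]-3,5-diethoxyphenol; 2 butanoyl chloride
Product: 16 2,4-bis[(3-butanoyl-2,4,6-trimethoxyphenyl)methyl]-3,5-diethoxyphenyl butanoate
Conditions: 2 (1.5 equiv), Et3N, DMAP (cat.), CH2Cl2, 0 → 23 °C
Reagents that add atoms: none
Why: DMAP-catalysed O-acylation of the only hydroxyl in the molecule; the acylpyridinium ion reaches the phenol despite its one ortho arm, and the ketones and ethers are inert.

**Step 7**
Reactants: 16 2,4-bis[(3-butanoyl-2,4,6-trimethoxyphenyl)methyl]-3,5-diethoxyphenyl butanoate
Product: 17 1-{3,5-bis[(3-butanoyl-2,4,6-trimethoxyphenyl)methyl]-2,4-diethoxy-6-hydroxyphenyl}butan-1-one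
Conditions: TiCl4 (4 equiv), CH2Cl2, 0 → 23 °C; 1 M HCl
Reagents that add atoms: none
Why: Lewis acid Fries rearrangement; ring C has a single free carbon, ortho to the ester oxygen and activated by two ethoxy groups, the para position is blocked and rings B and D are deactivated by their TiCl4-bound ketones, so the acyl group can arrive only at the intended carbon, where the titanium chelate of the ortho-hydroxy ketone holds it.

**Step 8**
Reactants: 17 1-{3,5-bis[(3-butanoyl-2,4,6-trimethoxyphenyl)methyl]-2,4-diethoxy-6-hydroxyphenyl}butan-1-one
Product: 18 1-{3,5-bis[(3-butanoyl-2,4,6-trihydroxyphenyl)methyl]-2,4,6-trihydroxyphenyl}butan-1-one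
Conditions: BBr3 (16 equiv), CH2Cl2, −78 → 23 °C; MeOH then H2O, 0 °C; degassed solvents
Reagents that add atoms: none
Why: Lewis acid cleavage of aryl alkyl ethers; BBr3 binds each ether oxygen and bromide removes the methyl or ethyl group by SN2 attack, fastest at oxygens chelated to a carbonyl, while the low temperature and aprotic medium should keep acid-mediated attack on the bridges slow.

**Step 9**
Reactants: 19 benzene-1,3,5-triol (phloroglucinol); 2 butanoyl chloride
Product: 20 1-(2,4,6-trihydroxyphenyl)butan-1-one
Conditions: AlCl3 (3.5 equiv), PhNO2/CH2Cl2, 0 → 23 °C; ice/HCl
Reagents that add atoms: none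
Why: Friedel-Crafts C-acylation of phloroglucinol; excess AlCl3 ties up the hydroxyls as aluminium phenoxides so that acylation goes to carbon, and the first acyl group deactivates the ring towards a second.

**Step 10**
Reactants: 20 1-(2,4,6-trihydroxyphenyl)butan-1-one
Product: 21 2-butanoyl-3,5-dihydroxy-4,4-dimethylcyclohexa-2,5-dien-1-one
Conditions: NaOMe (4 equiv), MeI (3 equiv), MeOH, 0 → 23 °C; HCl; chromatography
Reagents that add atoms: iodomethane, CI
Why: Dearomatizing geminal C-methylation of an acylphloroglucinol polyanion, the standard entry to acylfilicinic acids; after the first C-methylation the methylated carbon is the most nucleophilic site of the anion, so the second methyl group enters at the same carbon and locks the ring as the enolized triketone.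

**Step 11**
Reactants: 21 2-butanoyl-3,5-dihydroxy-4,4-dimethylcyclohexa-2,5-dien-1-one
Product: 22 2-butanoyl-6-[(dimethylamino)methyl]-3,5-dihydroxy-4,4-dimethylcyclohexa-2,5-dien-1-one
Conditions: CH2(NMe2)2 (1.5 equiv), CH2Cl2, 0 → 23 °C; evaporation, trituration
Reagents that add atoms: N,N,N',N'-tetramethylmethanediamine, CN(C)CN(C)C
Why: Mannich aminomethylation; the acidic enol protonates the aminal, which releases the N,N-dimethylmethyleneiminium ion, and the only free enol carbon of 21 attacks it, while the excess of aminal leaves no 21 to intercept the product, which is kept as its inner salt.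

**Step 12**
Reactants: 18 1-{3,5-bis[(3-butanoyl-2,4,6-trihydroxyphenyl)methyl]-2,4,6-trihydroxyphenyl}butan-1-one; 22 2-butanoyl-6-[(dimethylamino)methyl]-3,5-dihydroxy-4,4-dimethylcyclohexa-2,5-dien-1-one
Product: 25 1-{3,5-bis[(3-butanoyl-5-{[5-butanoyl-2,4-dihydroxy-3,3-dimethyl-6-oxocyclohexa-1,4-dien-1-yl]methyl}-2,4,6-trihydroxyphenyl)methyl]-2,4,6-trihydroxyphenyl}butan-1-one (the target), via methylidene trione 23 (not isolated), via mono-coupled tetramer 24 (not isolated)
Conditions: 22 (2.3 equiv), 1,4-dioxane, 70-80 °C, N2 sweep; dilute HCl wash
Reagents that add atoms: none
Why: Alkylation by a Mannich base through elimination and addition, as used for unsymmetrical methylene-bridged acylphloroglucinols; loss of dimethylamine from 22 gives the quinone-methide-like acceptor 23, which is attacked by the one free carbon of ring B and then of ring D (Friedel-Crafts-type conjugate addition, through 24), and the nitrogen sweep removes the amine so that the bridges are not left in contact with base.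

## Compound list

1 | 1,3,5-trimethoxybenzene | COc1cc(OC)cc(OC)c1 | starting material
2 | butanoyl chloride | CCCC(=O)Cl | starting material
3 | 1-(2,4,6-trimethoxyphenyl)butan-1-one | CCCC(=O)c1c(OC)cc(OC)cc1OC | intermediate
4 | 1-[3-(chloromethyl)-2,4,6-trimethoxyphenyl]butan-1-one | CCCC(=O)c1c(OC)cc(OC)c(CCl)c1OC | intermediate
5 | ethoxyacetylene | CCOC#C | starting material
6 | ethoxyethynyllithium | CCOC#C[Li] | intermediate
7 | ethoxyethynylzinc chloride | CCOC#C[Zn]Cl | intermediate
8 | 1-[3-(3-ethoxyprop-2-yn-1-yl)-2,4,6-trimethoxyphenyl]butan-1-one | CCOC#CCc1c(OC)cc(OC)c(C(=O)CCC)c1OC | intermediate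
9 | acetyl chloride | CC(=O)Cl | starting material
10 | ketene | C=C=O | intermediate
11 | 3-ethoxy-2-[(3-butanoyl-2,4,6-trimethoxyphenyl)methyl]cyclobut-2-en-1-one | CCOC1=C(Cc2c(OC)cc(OC)c(C(=O)CCC)c2OC)C(=O)C1 | intermediate
12 | 2-[(3-butanoyl-2,4,6-trimethoxyphenyl)methyl]-3-ethoxybuta-1,3-dien-1-one | C=C(OCC)C(Cc1c(OC)cc(OC)c(C(=O)CCC)c1OC)=C=O | intermediate
13 | 2,4-bis[(3-butanoyl-2,4,6-trimethoxyphenyl)methyl]-3-ethoxy-4-(1-ethoxyethenyl)cyclobut-2-en-1-one (racemic, transient) | O=C1C(Cc2c(OC)cc(OC)c(C(=O)CCC)c2OC)=C(OCC)C1(Cc3c(OC)cc(OC)c(C(=O)CCC)c3OC)C(OCC)=C | intermediate
14 | (3E)-2,4-bis[(3-butanoyl-2,4,6-trimethoxyphenyl)methyl]-3,5-diethoxyhexa-1,3,5-trien-1-one (ketene and ethoxyvinyl group cis) | O=C=C(Cc1c(OC)cc(OC)c(C(=O)CCC)c1OC)/C(OCC)=C(/Cc2c(OC)cc(OC)c(C(=O)CCC)c2OC)C(OCC)=C | intermediate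
15 | 2,4-bis[(3-butanoyl-2,4,6-trimethoxyphenyl)methyl]-3,5-diethoxyphenol | Oc1cc(OCC)c(Cc2c(OC)cc(OC)c(C(=O)CCC)c2OC)c(OCC)c1Cc3c(OC)cc(OC)c(C(=O)CCC)c3OC | intermediate
16 | 2,4-bis[(3-butanoyl-2,4,6-trimethoxyphenyl)methyl]-3,5-diethoxyphenyl butanoate | CCCC(=O)Oc1cc(OCC)c(Cc2c(OC)cc(OC)c(C(=O)CCC)c2OC)c(OCC)c1Cc3c(OC)cc(OC)c(C(=O)CCC)c3OC | intermediate
17 | 1-{3,5-bis[(3-butanoyl-2,4,6-trimethoxyphenyl)methyl]-2,4-diethoxy-6-hydroxyphenyl}butan-1-one | CCCC(=O)c1c(O)c(Cc2c(OC)cc(OC)c(C(=O)CCC)c2OC)c(OCC)c(Cc3c(OC)cc(OC)c(C(=O)CCC)c3OC)c1OCC | intermediate
18 | 1-{3,5-bis[(3-butanoyl-2,4,6-trihydroxyphenyl)methyl]-2,4,6-trihydroxyphenyl}butan-1-one | CCCC(=O)c1c(O)c(Cc2c(O)cc(O)c(C(=O)CCC)c2O)c(O)c(Cc3c(O)cc(O)c(C(=O)CCC)c3O)c1O | intermediate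
19 | benzene-1,3,5-triol (phloroglucinol) | Oc1cc(O)cc(O)c1 | starting material
20 | 1-(2,4,6-trihydroxyphenyl)butan-1-one | CCCC(=O)c1c(O)cc(O)cc1O | intermediate
21 | 2-butanoyl-3,5-dihydroxy-4,4-dimethylcyclohexa-2,5-dien-1-one | CCCC(=O)C1=C(O)C(C)(C)C(O)=CC1=O | intermediate
22 | 2-butanoyl-6-[(dimethylamino)methyl]-3,5-dihydroxy-4,4-dimethylcyclohexa-2,5-dien-1-one | CCCC(=O)C1=C(O)C(C)(C)C(O)=C(CN(C)C)C1=O | intermediate
23 | 2-butanoyl-3-hydroxy-4,4-dimethyl-6-methylidenecyclohex-2-ene-1,5-dione | CCCC(=O)C1=C(O)C(C)(C)C(=O)C(=C)C1=O | intermediate
24 | 1-{3-[(3-butanoyl-5-{[5-butanoyl-2,4-dihydroxy-3,3-dimethyl-6-oxocyclohexa-1,4-dien-1-yl]methyl}-2,4,6-trihydroxyphenyl)methyl]-5-[(3-butanoyl-2,4,6-trihydroxyphenyl)methyl]-2,4,6-trihydroxyphenyl}butan-1-one | CCCC(=O)C1=C(O)C(C)(C)C(O)=C(Cc2c(O)c(Cc3c(O)c(Cc4c(O)cc(O)c(C(=O)CCC)c4O)c(O)c(C(=O)CCC)c3O)c(O)c(C(=O)CCC)c2O)C1=O | intermediate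
25 | 1-{3,5-bis[(3-butanoyl-5-{[5-butanoyl-2,4-dihydroxy-3,3-dimethyl-6-oxocyclohexa-1,4-dien-1-yl]methyl}-2,4,6-trihydroxyphenyl)methyl]-2,4,6-trihydroxyphenyl}butan-1-one | CCCC(=O)C1=C(O)C(C)(C)C(O)=C(Cc2c(O)c(Cc3c(O)c(Cc4c(O)c(CC5=C(O)C(C)(C)C(O)=C(C(=O)CCC)C5=O)c(O)c(C(=O)CCC)c4O)c(O)c(C(=O)CCC)c3O)c(O)c(C(=O)CCC)c2O)C1=O | target

## Step count and least certain steps

Total step count: 12. Longest linear sequence: 9 steps (1, 2, 3, 4, 5, 6, 7, 8, 12); the end-ring branch (9, 10, 11) joins at step 12.

**Step 5 (key step).** The most likely failure is a mismatch of rates. The cyclobutenone 11 is a donor-stabilized vinylogous ester and may open only slowly at a temperature at which 8 already begins to lose ethene by retro-ene fragmentation. The ketene so formed would then consume 8 by its own [2+2] reaction. Photochemical opening is not available because of the aryl butyl ketones. The fallback uses Friedel-Crafts chemistry and gives up the ring construction; it sets out from 20 and 4 and comes back to the route at 17. Compound 20 would be O-ethylated at its two non-chelated hydroxyls (EtI, K2CO3, acetone) to 1-(2,4-diethoxy-6-hydroxyphenyl)butan-1-one F1. The only two free ring carbons of F1 would then be benzylated with two equivalents of 4 (ZnCl2 cat., CH2Cl2, or hexafluoroisopropanol without catalyst) to give 17, ready for step 8.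

**Step 12.** The most likely failure is exchange of the methylene bridges: the liberated amine deprotonates phenols of 18, 24 or 25, a bridge fragments by retro-Michael reaction, and recombination scrambles the chain length. Transfer of the methylene unit between two end rings to a symmetric dimer is a second drain. The fallback reverses the polarity; it sets out from 18 and 21 and comes back at 25. Compound 18 would be aminomethylated at the free carbons of rings B and D with CH2(NMe2)2 to the bis-Mannich base 1-{3,5-bis[(3-butanoyl-5-[(dimethylamino)methyl]-2,4,6-trihydroxyphenyl)methyl]-2,4,6-trihydroxyphenyl}butan-1-one F2, a phenolic Mannich base that should be storable. F2 would then be warmed with two equivalents of the strongly acidic 21, which protonates the benzylic amines, triggers loss of dimethylamine to ortho-quinone methides and traps each at its free enol carbon to give 25.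

**Step 8.** The most likely failures are acid-induced cleavage of a bridge (ipso-protonation of an electron-rich ring and loss of a stabilized benzylic cation), cyclodehydration of ortho,ortho'-dihydroxy diarylmethane units to xanthenes on warming, and incomplete cleavage of the two ethyl ethers. The fallback avoids ether protection of the trimer altogether, at the price of abandoning the ring construction; it sets out from 20 and comes back at 18. Compound 20 would be aminomethylated at both free ring carbons (CH2(NMe2)2, 2.2 equiv) to 1-{3,5-bis[(dimethylamino)methyl]-2,4,6-trihydroxyphenyl}butan-1-one F3. F3 would be heated with a large excess of 20 (1,4-dioxane, 80 °C), so that each quinone methide is capped by a fresh molecule of 20; the excess of 20 is recovered.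

**Step 4.** The most likely failure is that dimerization of ketene, or attack of acetyl chloride or triethylammonium chloride on the acid-sensitive ynol ether, outruns cycloaddition to the internal, more hindered alkyne. The fallback sets out from 8 and comes back at 11. Dichloroketene (Cl3CCOCl, zinc-copper couple, Et2O/DME) is far more electrophilic and slower to dimerize, and should add with the same regiochemistry to give 4,4-dichloro-3-ethoxy-2-[(3-butanoyl-2,4,6-trimethoxyphenyl)methyl]cyclobut-2-en-1-one F4. Reductive removal of both chlorines (Zn dust, AcOH, TMEDA, EtOH, 0 °C) would then give 11.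

**Step 3.** The most likely failures are ionization of 4 by ZnCl2 with capture of the benzylic cation by the electron-rich triple bond of 8 or by a second arene, isomerization of the skipped alkyne to an allenyl ether, and hydration of the ynol ether to an ester during work-up. The fallback replaces the zinc reagent made in the flask by an isolated, neutral tin acetylide; it sets out from 5 and 4 and comes back at 8. Compound 5 would be converted (n-BuLi, then Bu3SnCl) into tributyl(ethoxyethynyl)stannane F5, purified by distillation, and coupled with 4 under Stille conditions (Pd(PPh3)4, a zerovalent palladium complex, toluene, 50 °C) in the absence of any Lewis acid or base.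

## Further compounds

F1 | step 5 | 1-(2,4-diethoxy-6-hydroxyphenyl)butan-1-one | CCCC(=O)c1c(O)cc(OCC)cc1OCC
F2 | step 12 | 1-{3,5-bis[(3-butanoyl-5-[(dimethylamino)methyl]-2,4,6-trihydroxyphenyl)methyl]-2,4,6-trihydroxyphenyl}butan-1-one | CCCC(=O)c1c(O)c(Cc2c(O)c(CN(C)C)c(O)c(C(=O)CCC)c2O)c(O)c(Cc3c(O)c(CN(C)C)c(O)c(C(=O)CCC)c3O)c1O
F3 | step 8 | 1-{3,5-bis[(dimethylamino)methyl]-2,4,6-trihydroxyphenyl}butan-1-one | CCCC(=O)c1c(O)c(CN(C)C)c(O)c(CN(C)C)c1O
F4 | step 4 | 4,4-dichloro-3-ethoxy-2-[(3-butanoyl-2,4,6-trimethoxyphenyl)methyl]cyclobut-2-en-1-one | CCOC1=C(Cc2c(OC)cc(OC)c(C(=O)CCC)c2OC)C(=O)C1(Cl)Cl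
F5 | step 3 | tributyl(ethoxyethynyl)stannane | CCCC[Sn](CCCC)(CCCC)C#COCC
A1 | alternative 1 | nonamethyl ether of the target (rings B, C and D as methyl ethers) | CCCC(=O)c1c(OC)c(Cc2c(OC)c(CC3=C(O)C(C)(C)C(O)=C(C(=O)CCC)C3=O)c(OC)c(C(=O)CCC)c2OC)c(OC)c(Cc2c(OC)c(CC3=C(O)C(C)(C)C(O)=C(C(=O)CCC)C3=O)c(OC)c(C(=O)CCC)c2OC)c1OC
A2 | alternative 1 | B-C-D nonamethyl ether carrying on rings B and D a 2-(methoxycarbonyl)-2-methyl-1,3,5-trioxo chain (bis(triketo ester), mixture of diastereomers at the two enolizable chain CH) | CCCC(=O)c1c(OC)c(Cc2c(OC)c(CC(C(=O)CC(=O)CCC)C(=O)C(C)(C)C(=O)OC)c(OC)c(C(=O)CCC)c2OC)c(OC)c(Cc3c(OC)c(CC(C(=O)CC(=O)CCC)C(=O)C(C)(C)C(=O)OC)c(OC)c(C(=O)CCC)c3OC)c1OC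
A3 | alternative 2 | 1-{3,5-bis[(3-butanoyl-2,4,6-trimethoxyphenyl)methyl]-2-hydroxy-4,6-dimethoxyphenyl}butan-1-one | CCCC(=O)c1c(O)c(Cc2c(OC)cc(OC)c(C(=O)CCC)c2OC)c(OC)c(Cc2c(OC)cc(OC)c(C(=O)CCC)c2OC)c1OC
A4 | alternative 2 | 2,4-bis[(3-butanoyl-2,4,6-trimethoxyphenyl)methyl]-3,5-dimethoxy-6-(trimethylsilyl)phenyl trifluoromethanesulfonate | C[Si](C)(C)c1c(OS(=O)(=O)C(F)(F)F)c(Cc2c(OC)cc(OC)c(C(=O)CCC)c2OC)c(OC)c(Cc3c(OC)cc(OC)c(C(=O)CCC)c3OC)c1OC
A5 | alternative 2 | ring C aryne: 3,5-bis[(3-butanoyl-2,4,6-trimethoxyphenyl)methyl]-4,6-dimethoxybenzyne | COC1=C(Cc2c(OC)cc(OC)c(C(=O)CCC)c2OC)C(OC)=C(Cc2c(OC)cc(OC)c(C(=O)CCC)c2OC)C#C1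
A6 | alternative 2 | butanoic acid | CCCC(=O)O
A7 | alternative 3 | 1-{3,5-bis[(3-butanoyl-4-ethoxy-2,6-dihydroxyphenyl)methyl]-2,4,6-trimethoxyphenyl}butan-1-one | CCCC(=O)c1c(OC)c(Cc2c(O)cc(OCC)c(C(=O)CCC)c2O)c(OC)c(Cc2c(O)cc(OCC)c(C(=O)CCC)c2O)c1OC
A8 | alternative 3 | 1-{2,4,6-trimethoxy-3,5-bis[2-(1-(trimethylsilyloxy)ethenyl)-3,3-bis(trimethylsilyloxy)prop-2-en-1-yl]phenyl}butan-1-one | CCCC(=O)c1c(OC)c(CC(C(=C)O[Si](C)(C)C)=C(O[Si](C)(C)C)O[Si](C)(C)C)c(OC)c(CC(C(=C)O[Si](C)(C)C)=C(O[Si](C)(C)C)O[Si](C)(C)C)c1OC
A9 | alternative 3 | 1-ethoxyhex-1-yn-3-one | CCCC(=O)C#COCC
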